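(The data come from a simulation with made-up constants; scatter was added.)

Work in decades, the unit of a common logarithm, and ask what the answer "all alike" would take.

the same everywhere: starting material 0.40 M; free catalyst 1 mol%
- cedar: impurity 0.87 mM; temperature −15 °C; run made earlier
- alder: impurity 2 mM; temperature 18 °C; run made earlier
- Monday's: impurity 1.3 mM; temperature 30 °C; time 20 h
- Friday's: impurity 1.3 mM; temperature −30 °C; time 20 h
- Saturday's: impurity 1.3 mM; temperature 0 °C; time 20 h

| run | time / h | target / % |
|---|---|---|
| cedar | 10.0 | 0.2 |
| cedar | 15.0 | 1.4 |
| cedar | 25.0 | 1.8 |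
| cedar | 40.0 | 2.9 |
| cedar | 72.0 | 4.6 |
| cedar | 120 | 2.4 |
| alder | 4.00 | 8.1 |
| alder | 8.00 | 8.5 |
| alder | 10.0 | 9.9 |
| alder | 15.0 | 10.6 |
| alder | 20.0 | 9.6 |

(scatter of a reading: 1 percentage point)
1. the flask with the highest amount of target, in percent of the starting material charged ("all alike" if they lie within 1.5 percentage points) (Monday's / Friday's / Saturday's / all alike)
2. final target, as a percentage of the starting material charged, in Monday's
3. final target, as a percentage of the starting material charged, in Friday's
4. final target, as a percentage of the starting material charged, in Saturday's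


Friday's, at −30 °C, would have to come within 1.5 percentage points of Monday's. If Monday's levels as alder did, that is an assumption, since impurity and temperature moved together, and Friday's would need 8.10 %.

Call the climb a run's reading divided by its time (the initial rate, in the usual term). Cedar reads 2.9 % at 40.0 h and alder 8.1 % at 4.00 h:

alder's climb over cedar's: 27.9, or 1.45 decades

Friday's below cedar, as a share of the cedar-to-alder span: 0.455, or 0.657 decades

The cold yield, meaning cedar's climb lowered by those decades and run for 20 h, is my own number:

cold yield: 0.319 %

distance from "all alike": 1.40 decades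

Cedar's reading enters the cold yield directly and through the ratio of climbs, so a reading one standard deviation higher shortens this distance by 0.187 decades, much less than the distance. Alder reads 8.1 % at 4.00 h and 9.6 % at 20.0 h, so it is already near level and its climb is a floor. A steeper climb pushes the cold yield lower.

The forecast says Monday's, with 9 %, 0.8 % and 5 % for Monday's, Friday's and Saturday's: “Friday's is only about 10% complete, so under 1%.” Its Friday's figure stands above my cold yield.

    starting material + free catalyst ⇌ target + free catalyst, rate k1*[starting material]*[free catalyst] forward; the back reaction follows from the equilibrium constant (K = 2.90, k = 0.782 /M/min, Ea = 65.0 kJ/mol, ΔH = −21.0 kJ/mol)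
    target ⇌ isomer of the product A (K = 10.0, k = 0.00182 /min, Ea = 85.0 kJ/mol, ΔH = −25.0 kJ/mol)
    isomer of the product A ⇌ isomer of the product B (K = 0.455, k = 0.00430 /min, Ea = 97.0 kJ/mol, ΔH = 14.0 kJ/mol)
    isomer of the product B + free catalyst ⇌ starting material + free catalyst, rate k4*[free catalyst]*[isomer of the product B] forward; the back reaction follows from the equilibrium constant (k = 3.98 /M/min, Ea = 62.0 kJ/mol)
    free catalyst + impurity → spent catalyst A (k = 982 /M/min, Ea = 50.0 kJ/mol)
    2 free catalyst → spent catalyst B (k = 0.603 /M/min, Ea = 59.0 kJ/mol)
    starting material + free catalyst → spent catalyst C (k = 0.00150 /M/min, Ea = 65.0 kJ/mol)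
    (constants at 0 °C)

Monday's gave 12.4 %, Saturday's 5.93 % and Friday's 0.297 %, against a cold yield of 0.319 %, which puts Friday's 1.56 decades from "all alike". In Friday's at 10.0 h, starting material stood at 1.24 % and isomer of the product B at 92.9 %. By 20.0 h that isomer had fallen to 87.4 %, isomer of the product A had risen to 11.1 %, and target had crept from 0.259 % to 0.297 %. Carried on to 3.0 d, the cold yield's climb reaches 1.15 %, and Friday's flask read then holds 0.448 % of target.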